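**Strategy.** The route rests on disconnecting the bond between the ring B ketone carbon C5 and the benzo carbon C5a of the naphtho[1,2-b]furan core. The precursor is a tricyclic tert-butyl β-keto ester in which the furan, the seven-membered phthaloyl ring and a phenyl group on furan carbon C9b are already in place. On heating it should lose tert-butanol to an α-oxoketene; its C4=C5 bond, the furan C3a=C9b bond and one phenyl C=C bond form a hexatriene, and 6π-electrocyclisation onto the unsubstituted phenyl ortho C–H, then tautomerisation, closes ring B and gives radermachol directly under neutral conditions. The tricycle is built on 2,3-dibromofuran by three cross-couplings, a dibromination and two anionic acylations.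

Key step: step 7

Remark on numbering and assumptions: monocyclic furans carry ordinary furan locants. For the core of radermachol the naphtho[1,2-b]furan locants are used: O1, C2 (2-methylprop-1-enyl), C3, C3a, C4, C5 (ring B ketone), C5a–C9a (benzo ring C), C9b. Ring A is the benzo ring of the seven-membered ring. Radermachol is taken as the tautomer drawn (C5 ketone, enol on the seven-membered ring). It has no stereocentre; the labile stereocentres of 12 and 17 are racemic and disappear. Reagent 4 is assumed to be bought as its commercial ether solution.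

**Step 1**
Reactants: 1 2,3-dibromofuran; 2 phenylboronic acid
Product: 3 3-bromo-2-phenylfuran
Conditions: Pd(PPh3)4 (3 mol %), Na2CO3 (aq), DME, 80 °C
Reagents that add atoms: none
Why: Suzuki–Miyaura coupling; oxidative addition is faster at the C2–Br bond next to the ring oxygen than at C3–Br, so one equivalent of 2 should arylate C2 only.

**Step 2**
Reactants: 3 3-bromo-2-phenylfuran; 4 (2-tert-butoxy-2-oxoethyl)zinc chloride
Product: 5 tert-butyl 2-(2-phenylfuran-3-yl)acetate
Conditions: Pd(dba)2 (2 mol %), P(t-Bu)3 (2 mol %), THF, 25 → 50 °C
Reagents that add atoms: none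
Why: Palladium-catalysed α-arylation of an ester through its Reformatsky zinc enolate (Negishi-type coupling), which is mild enough to avoid diarylation and should tolerate the ortho phenyl group.

**Step 3**
Reactants: 5 tert-butyl 2-(2-phenylfuran-3-yl)acetate
Product: 7 tert-butyl 2-(4,5-dibromo-2-phenylfuran-3-yl)acetate, via 5-bromofuran 6 (not isolated)
Conditions: NBS (2.1 equiv), DMF, 0 → 25 °C, dark
Reagents that add atoms: N-bromosuccinimide, O=C1CCC(=O)N1Br
Why: Electrophilic aromatic bromination; the free α position C5 reacts first and the only remaining furan position C4 second, while the phenyl ring and the tert-butyl ester should be inert to NBS in the dark.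

**Step 4**
Reactants: 7 tert-butyl 2-(4,5-dibromo-2-phenylfuran-3-yl)acetate; 8 4,4,5,5-tetramethyl-2-(2-methylprop-1-enyl)-1,3,2-dioxaborolane
Product: 9 tert-butyl 2-[4-bromo-5-(2-methylprop-1-enyl)-2-phenylfuran-3-yl]acetate
Conditions: 8 (1.05 equiv), Pd(PPh3)4 (5 mol %), K2CO3 (aq), 1,4-dioxane, 70 °C
Reagents that add atoms: none
Why: Site-selective Suzuki–Miyaura coupling; the α C5–Br bond adds to zerovalent palladium faster than the β C4–Br bond, so the side chain should enter at C5 and leave C4–Br for step 6.

**Step 5**
Reactants: 9 tert-butyl 2-[4-bromo-5-(2-methylprop-1-enyl)-2-phenylfuran-3-yl]acetate; 10 dimethyl phthalate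
Product: 12 tert-butyl 2-[4-bromo-5-(2-methylprop-1-enyl)-2-phenylfuran-3-yl]-3-[2-(methoxycarbonyl)phenyl]-3-oxopropanoate (racemic keto–enol mixture), via lithium enolate 11 (not isolated)
Conditions: LiN(SiMe3)2 (2.2 equiv), THF, −78 °C; 10 (3 equiv), −78 → 0 °C; aq. NH4Cl
Reagents that add atoms: none
Why: Crossed Claisen condensation of an ester enolate with an excess of a non-enolisable diester; the second equivalent of base stores the product as its stabilised enolate, which drives the acylation and should prevent a second one.

**Step 6**
Reactants: 12 tert-butyl 2-[4-bromo-5-(2-methylprop-1-enyl)-2-phenylfuran-3-yl]-3-[2-(methoxycarbonyl)phenyl]-3-oxopropanoate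
Product: 15 tert-butyl 5-hydroxy-1-(2-methylprop-1-enyl)-10-oxo-3-phenyl-10H-benzo[5,6]cyclohepta[1,2-c]furan-4-carboxylate (enol form), via sodium enolate 13 (not isolated), via furyllithium 14 (not isolated)
Conditions: NaH (1.05 equiv), THF, 0 °C; t-BuLi (2.05 equiv), −78 → −20 °C; aq. NH4Cl
Reagents that add atoms: none
Why: Parham cyclisation; with the β-keto ester masked as its enolate, bromine–lithium exchange at furan C4 should outrun carbonyl addition at −78 °C, and the furyllithium can reach only the aryl methyl ester, so acyl substitution closes the seven-membered ring (7-exo-trig).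

**Step 7**
Reactants: 15 tert-butyl 5-hydroxy-1-(2-methylprop-1-enyl)-10-oxo-3-phenyl-10H-benzo[5,6]cyclohepta[1,2-c]furan-4-carboxylate
Product: 18 radermachol, via acylketene 16 (not isolated), via cyclohexadienone 17 (not isolated)
Conditions: xylenes (0.01 M), 4 Å molecular sieves, 140 °C, argon
Reagents that add atoms: none
Why: Heating the enolised tert-butyl β-keto ester should expel tert-butanol through a six-membered transition state and give the α-oxoketene 16, in which (radermachol locants) the ketene C4=C5 bond, the furan C3a=C9b bond and the C9a=C5a bond of the phenyl ring form a cis-locked 1,3,5-hexatriene. Thermal 6π-electrocyclisation (formally disrotatory, with in-plane attack on the ketene carbon also possible) joins C5 to the unsubstituted ortho carbon C5a and closes the six-membered ring B as dienone 17; a proton shift from C5a to oxygen then restores the phenyl and furan rings and ends at the hydrogen-bonded tautomer 18. The closest known reactions are the ketene-onto-arene ring closure that ends the Danheiser, Moore and Dötz benzannulations and the thermal Conrad–Limpach and Gould–Jacobs cyclisations, and the ketene source is the established thermolysis of tert-butyl β-keto esters. No stereocentre remains, since the C5a stereocentre of 17 is lost on tautomerisation. Only site selectivity is needed: the seven-membered ring holds the ketene carbon peri to the C9b phenyl group, the two ortho positions of that phenyl are equivalent, and no other π bond can complete a six-membered ring. High dilution, molecular sieves and escape of tert-butanol should suppress re-addition, hydrolysis with decarboxylation and ketene dimerisation.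

**Compound list**
1 | 2,3-dibromofuran | Brc1occc1Br | starting material
2 | phenylboronic acid | OB(O)c1ccccc1 | starting material
3 | 3-bromo-2-phenylfuran | Brc1ccoc1-c1ccccc1 | intermediate
4 | (2-tert-butoxy-2-oxoethyl)zinc chloride | CC(C)(C)OC(=O)C[Zn]Cl | starting material
5 | tert-butyl 2-(2-phenylfuran-3-yl)acetate | CC(C)(C)OC(=O)Cc1ccoc1-c1ccccc1 | intermediate
6 | tert-butyl 2-(5-bromo-2-phenylfuran-3-yl)acetate | CC(C)(C)OC(=O)Cc1cc(Br)oc1-c1ccccc1 | intermediate
7 | tert-butyl 2-(4,5-dibromo-2-phenylfuran-3-yl)acetate | CC(C)(C)OC(=O)Cc1c(Br)c(Br)oc1-c1ccccc1 | intermediate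
8 | 4,4,5,5-tetramethyl-2-(2-methylprop-1-enyl)-1,3,2-dioxaborolane | CC(C)=CB1OC(C)(C)C(C)(C)O1 | starting material
9 | tert-butyl 2-[4-bromo-5-(2-methylprop-1-enyl)-2-phenylfuran-3-yl]acetate | CC(C)=Cc1oc(-c2ccccc2)c(CC(=O)OC(C)(C)C)c1Br | intermediate
10 | dimethyl phthalate | COC(=O)c1ccccc1C(=O)OC | starting material
11 | lithium enolate of 9 | CC(C)=Cc1oc(-c2ccccc2)c(C=C([O-])OC(C)(C)C)c1Br.[Li+] | intermediate
12 | tert-butyl 2-[4-bromo-5-(2-methylprop-1-enyl)-2-phenylfuran-3-yl]-3-[2-(methoxycarbonyl)phenyl]-3-oxopropanoate (racemic) | CC(C)=Cc1oc(-c2ccccc2)c(C(C(=O)OC(C)(C)C)C(=O)c2ccccc2C(=O)OC)c1Br | intermediate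
13 | sodium enolate of 12 | CC(C)=Cc1oc(-c2ccccc2)c(C(C(=O)OC(C)(C)C)=C([O-])c2ccccc2C(=O)OC)c1Br.[Na+] | intermediate
14 | sodium enolate of 12 lithiated at furan C4 | CC(C)=Cc1oc(-c2ccccc2)c(C(C(=O)OC(C)(C)C)=C([O-])c2ccccc2C(=O)OC)c1[Li].[Na+] | intermediate
15 | tert-butyl 5-hydroxy-1-(2-methylprop-1-enyl)-10-oxo-3-phenyl-10H-benzo[5,6]cyclohepta[1,2-c]furan-4-carboxylate (furan fused through its 3,4-bond to a benzo-annulated seven-membered ring; enol form) | CC(C)=Cc1oc(-c2ccccc2)c2c1C(=O)c1ccccc1C(O)=C2C(=O)OC(C)(C)C | intermediate
16 | 1-(2-methylprop-1-enyl)-4-(oxomethylidene)-3-phenyl-4H-benzo[5,6]cyclohepta[1,2-c]furan-5,10-dione (α-oxoketene) | CC(C)=Cc1oc(-c2ccccc2)c2c1C(=O)c1ccccc1C(=O)C2=C=O | intermediate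
17 | electrocyclisation product, ring B closed, 5a-H cyclohexadienone (racemic) | CC(C)=CC1=C2C(=O)c3ccccc3C(=O)C3=C2C(O1)=C1C=CC=CC1C3=O | intermediate
18 | radermachol | CC(C)=Cc1oc2c3c(c(O)c4ccccc4c(=O)c13)C(=O)c1ccccc1-2 | target

**Step count and risks**
Total step count: 7. Longest linear sequence: 7 steps (1 → 18).

Steps most likely to fail:

1. Step 7. The α-oxoketene may fail to close onto the phenyl ring and be consumed instead by re-addition of tert-butanol, by hydrolysis and decarboxylation through traces of water, or by dimerisation; the tert-butyl ester may also fragment to isobutene and a β-keto acid that decarboxylates. The fallback forms the same ring bond by Friedel–Crafts acylation on a substrate without the acid-sensitive side chain and attaches that chain last. It sets out from 5: one equivalent of NBS should give tert-butyl 2-(5-bromo-2-phenylfuran-3-yl)acetate 6, isolated this time. Its lithium enolate (LiN(SiMe3)2, THF, −78 °C) is acylated with phthalic anhydride to 2-[2-(5-bromo-2-phenylfuran-3-yl)-3-tert-butoxy-3-oxopropanoyl]benzoic acid F1. P2O5 in MeSO3H (25–50 °C) should cleave the tert-butyl ester and effect two Friedel–Crafts acylations, onto the phenyl ortho carbon and onto furan C4, to give the 2-bromo analogue of radermachol F2. Suzuki–Miyaura coupling of F2 with 8 (Pd(PPh3)4, K2CO3, dioxane/water) comes back to the route at 18.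

2. Step 6. tert-Butyllithium may add to the methyl ester or the ketone before the exchange, and the furyllithium may be protonated before it cyclises (loss of bromine without ring closure) or attack a second molecule. The fallback closes the seven-membered ring through its other bond. It sets out from 9: carbonylative Suzuki–Miyaura coupling with 2-(methoxycarbonyl)phenylboronic acid (Pd(OAc)2, P(1-adamantyl)2(n-Bu), K2CO3, CO 5 bar, toluene, 100 °C) should give tert-butyl 2-[4-(2-methoxycarbonylbenzoyl)-5-(2-methylprop-1-enyl)-2-phenylfuran-3-yl]acetate F3. Dieckmann condensation of the acetate enolate onto the aryl methyl ester (KOt-Bu, THF, 0 °C) comes back to the route at 15, so steps 5 and 6 are both bypassed.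

3. Step 5. After the first acylation the product enolate may attack the neighbouring methyl ester (O-acylation to a 3-ylidenephthalide or C-acylation to a 2,2-disubstituted indane-1,3-dione), or a second enolate may acylate the remaining ester. The fallback uses an acyl donor whose second carbonyl becomes an inert carboxylate. It sets out from 9: the lithium enolate 11 opens phthalic anhydride to give 2-{2-[4-bromo-5-(2-methylprop-1-enyl)-2-phenylfuran-3-yl]-3-tert-butoxy-3-oxopropanoyl}benzoic acid F4. Selective O-methylation of the carboxylic acid (MeI, NaHCO3, DMF, 25 °C) comes back to the route at 12.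

**Further compounds**
F1 | step 7 | 2-[2-(5-bromo-2-phenylfuran-3-yl)-3-tert-butoxy-3-oxopropanoyl]benzoic acid | CC(C)(C)OC(=O)C(C(=O)c1ccccc1C(=O)O)c1cc(Br)oc1-c1ccccc1
F2 | step 7 | 2-bromo analogue of radermachol (bromine in place of the 2-methylprop-1-enyl group) | Brc1oc2c3c(c(O)c4ccccc4c(=O)c13)C(=O)c1ccccc1-2
F3 | step 6 | tert-butyl 2-[4-(2-methoxycarbonylbenzoyl)-5-(2-methylprop-1-enyl)-2-phenylfuran-3-yl]acetate | CC(C)=Cc1oc(-c2ccccc2)c(CC(=O)OC(C)(C)C)c1C(=O)c1ccccc1C(=O)OC
F4 | step 5 | 2-{2-[4-bromo-5-(2-methylprop-1-enyl)-2-phenylfuran-3-yl]-3-tert-butoxy-3-oxopropanoyl}benzoic acid | CC(C)=Cc1oc(-c2ccccc2)c(C(C(=O)OC(C)(C)C)C(=O)c2ccccc2C(=O)O)c1Br
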